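Assumption: the SMILES is read as (8R,12S,15S,5Z,13E), that is (15S)-PGA2 methyl ester 15-acetate. Prostaglandin numbering (C1–C20) is used in the comments. Two operations run in one flask without isolation count as one step.

## Retrosynthetic overview
1. C7–C8 is cut last. It comes from trans-selective α'-alkylation of the cross-conjugated enolate of an (S)-4-alkenylcyclopent-2-enone with the (Z)-allylic iodide of the α-chain, which sets C8.
2. C12–C13 is the key bond. It comes from a Pd(II)-catalysed, hydroxyl-directed, enantioselective oxidative boron-Heck desymmetrisation of cyclopent-3-en-1-ol by the ω-chain (E)-alkenylboronate, which sets C12. Oxidation of the alcohol to the enone follows.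
3. ω-Chain: hexanoyl chloride and ethynyltrimethylsilane (acyl Sonogashira), asymmetric transfer hydrogenation (sets C15), acetate formation, and hydroboration (sets 13E).
4. α-Chain: hex-5-ynoic acid and formaldehyde, esterification, Lindlar reduction (sets 5Z), then iodide formation.
5. Rings: the only carbocycle is bought as cyclopent-3-en-1-ol, so no ring is formed.

## Route

Step 1
Reactants: 1 hexanoyl chloride; 2 ethynyltrimethylsilane
Product: 3 1-(trimethylsilyl)oct-1-yn-3-one
Conditions: PdCl2(PPh3)2 (2 mol %), CuI (4 mol %), Et3N (1.1 equiv), THF, rt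
Reagents that add atoms: none
Why: Acyl Sonogashira coupling, in which Pd(0) inserts into the C(O)–Cl bond, the copper acetylide of 2 transmetalates, and reductive elimination at rt outruns decarbonylation while the silyl group blocks the other alkyne terminus.

Step 2
Reactants: 3 1-(trimethylsilyl)oct-1-yn-3-one
Product: 4 (S)-1-(trimethylsilyl)oct-1-yn-3-ol
Conditions: Ru[(S,S)-TsDPEN](p-cymene) (1 mol %), i-PrOH, rt
Reagents that add atoms: none
Why: Noyori asymmetric transfer hydrogenation, in which the alkynyl group takes the place of the aryl group in the Ru–H/N–H transition state, so the (S,S) catalyst gives the (S)-propargylic alcohol (C15, typically ≥97 % ee) and leaves the alkyne untouched.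

Step 3
Reactants: 4 (S)-1-(trimethylsilyl)oct-1-yn-3-ol
Product: 6 (S)-oct-1-yn-3-yl acetate, via (S)-oct-1-yn-3-ol 5 (not isolated)
Conditions: K2CO3 (0.1 equiv), MeOH, rt; concentrate; Ac2O, pyridine, DMAP (cat.), 0 °C → rt
Reagents that add atoms: acetic anhydride CC(=O)OC(C)=O
Why: Methoxide-catalysed C(sp)–Si methanolysis followed by DMAP-catalysed O-acetylation, neither of which touches the C15–O bond, so the configuration is retained.

Step 4
Reactants: 6 (S)-oct-1-yn-3-yl acetate
Product: 7 (1E,3S)-1-(4,4,5,5-tetramethyl-1,3,2-dioxaborolan-2-yl)oct-1-en-3-yl acetate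
Conditions: HBpin (1.2 equiv), Cy2BH (10 mol %), neat, rt
Reagents that add atoms: pinacolborane B1OC(C)(C)C(C)(C)O1
Why: Dialkylborane-catalysed syn, anti-Markovnikov hydroboration of a terminal alkyne puts boron on the free terminus and gives only the (E)-alkenylboronate, and the ester is tolerated.

Step 5
Reactants: 7 (1E,3S)-1-(4,4,5,5-tetramethyl-1,3,2-dioxaborolan-2-yl)oct-1-en-3-yl acetate; 8 cyclopent-3-en-1-ol (3 equiv)
Product: 9 (1E,3S)-1-[(1R,4S)-4-hydroxycyclopent-2-en-1-yl]oct-1-en-3-yl acetate (cis ring)
Conditions: Pd(MeCN)2(OTs)2 (8 mol %), (S)-t-Bu-5-CF3-PyOx (16 mol %; its antipode if the sense of induction is opposite), Cu(OTf)2 (8 mol %), 3 Å MS, O2 (1 atm), DMF, rt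
Reagents that add atoms: none
Why: Proposed new method: an enantioselective, hydroxyl-directed oxidative boron-Heck desymmetrisation with an alkenylboronate, in which B-to-Pd transmetalation onto the cationic (PyOx)Pd(II) gives an (E)-alkenyl-Pd(II) species, the homoallylic OH of 8 steers it to its own ring face while the ligand picks one of the two enantiotopic olefin carbons, syn-carbopalladation makes C12–C13 and sets C12, the only syn β-hydrogen is on C10 (H12 is anti, and H9 is anti because Pd sits cis to OH, so there is no chain-walk to a ketone), β-hydride elimination releases the cis-4-alkenylcyclopent-2-enol, and O2/Cu returns Pd(0) to Pd(II); the closest known reaction types are the Heck–Matsuda desymmetrisation of cyclopent-3-enol with arenediazonium salts, enantioselective oxidative Heck reactions of arylboronic acids with PyOx ligands, and the non-asymmetric base-free oxidative Heck coupling of alkenyl-Bpin esters, but an alkenylboron partner has not been used in such a desymmetrisation.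

Step 6
Reactants: 9 (1E,3S)-1-[(1R,4S)-4-hydroxycyclopent-2-en-1-yl]oct-1-en-3-yl acetate
Product: 10 (1E,3S)-1-[(1S)-4-oxocyclopent-2-en-1-yl]oct-1-en-3-yl acetate
Conditions: Dess–Martin periodinane (1.2 equiv), CH2Cl2, 0 °C → rt
Reagents that add atoms: none
Why: Dess–Martin oxidation of the allylic alcohol runs without base, so the doubly allylic C12–H is neither epimerised nor moved into conjugation, and the auxiliary C9 carbinol centre is erased on purpose.

Step 7
Reactants: 11 hex-5-ynoic acid; 12 formaldehyde (used as paraformaldehyde)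
Product: 14 7-hydroxyhept-5-ynoic acid, via dilithium hex-5-ynoate acetylide 13 (not isolated)
Conditions: n-BuLi (2.1 equiv), THF, −78 → 0 °C; (CH2O)n, 0 °C → rt; aq HCl
Reagents that add atoms: none
Why: Acetylide hydroxymethylation, in which the first equivalent of base masks the acid as its carboxylate, the second removes only the alkyne C–H, and the acetylide adds to formaldehyde to install C7.

Step 8
Reactants: 14 7-hydroxyhept-5-ynoic acid
Product: 15 methyl 7-hydroxyhept-5-ynoate
Conditions: MeOH, p-TsOH (cat.), reflux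
Reagents that add atoms: methanol CO
Why: Fischer esterification driven by methanol as solvent, with the propargylic alcohol inert.

Step 9
Reactants: 15 methyl 7-hydroxyhept-5-ynoate
Product: 16 methyl (Z)-7-hydroxyhept-5-enoate
Conditions: H2 (1 atm), Lindlar catalyst, quinoline, EtOAc, rt
Reagents that add atoms: none
Why: Lindlar semihydrogenation delivers both hydrogens to one face of the alkyne on the poisoned Pd surface and stops at the (Z)-alkene (5Z).

Step 10
Reactants: 16 methyl (Z)-7-hydroxyhept-5-enoate
Product: 17 methyl (Z)-7-iodohept-5-enoate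
Conditions: I2, PPh3, imidazole, CH2Cl2, 0 °C, dark; used fresh
Reagents that add atoms: iodine II
Why: Appel-type (Garegg–Samuelsson) iodination is an SN2 displacement of the alkoxyphosphonium at the primary allylic carbon under near-neutral conditions, so the Z geometry is kept.

Step 11
Reactants: 10 (1E,3S)-1-[(1S)-4-oxocyclopent-2-en-1-yl]oct-1-en-3-yl acetate; 17 methyl (Z)-7-iodohept-5-enoate
Product: 19 methyl (5Z)-7-{(1R,2S)-2-[(1E,3S)-3-acetoxyoct-1-en-1-yl]-5-oxocyclopent-3-en-1-yl}hept-5-enoate, via lithium cross-conjugated dienolate 18 (not isolated)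
Conditions: LiHMDS (1.05 equiv), THF, −78 °C; 17 (1.5 equiv), DMPU, −78 → −40 °C; aq NH4Cl
Reagents that add atoms: none
Why: Kinetic α'-deprotonation of the enone (the ketone is about 5 pKa units more acidic than the acetate) and SN2 enolate alkylation by the reactive allylic iodide on the face anti to the C12 side chain sets 8R (trans, also the thermodynamic isomer), and the low temperature keeps C12–H in place.

## Compound list
1 | hexanoyl chloride | CCCCCC(=O)Cl | starting material
2 | ethynyltrimethylsilane | C#C[Si](C)(C)C | starting material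
3 | 1-(trimethylsilyl)oct-1-yn-3-one | CCCCCC(=O)C#C[Si](C)(C)C | intermediate
4 | (S)-1-(trimethylsilyl)oct-1-yn-3-ol | CCCCC[C@@H](C#C[Si](C)(C)C)O | intermediate
5 | (S)-oct-1-yn-3-ol (not isolated) | CCCCC[C@@H](C#C)O | intermediate
6 | (S)-oct-1-yn-3-yl acetate | CCCCC[C@@H](C#C)OC(C)=O | intermediate
7 | (1E,3S)-1-(4,4,5,5-tetramethyl-1,3,2-dioxaborolan-2-yl)oct-1-en-3-yl acetate | CCCCC[C@@H](/C=C/B1OC(C)(C)C(C)(C)O1)OC(C)=O | intermediate
8 | cyclopent-3-en-1-ol | OC1CC=CC1 | starting material
9 | (1E,3S)-1-[(1R,4S)-4-hydroxycyclopent-2-en-1-yl]oct-1-en-3-yl acetate | CCCCC[C@@H](/C=C/[C@H]1C=C[C@@H](O)C1)OC(C)=O | intermediate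
10 | (1E,3S)-1-[(1S)-4-oxocyclopent-2-en-1-yl]oct-1-en-3-yl acetate | CCCCC[C@@H](/C=C/[C@H]1C=CC(=O)C1)OC(C)=O | intermediate
11 | hex-5-ynoic acid | C#CCCCC(=O)O | starting material
12 | formaldehyde (as paraformaldehyde) | C=O | starting material
13 | dilithium hex-5-ynoate acetylide (not isolated) | [Li+].[Li+].[C-]#CCCCC(=O)[O-] | intermediate
14 | 7-hydroxyhept-5-ynoic acid | OCC#CCCCC(=O)O | intermediate
15 | methyl 7-hydroxyhept-5-ynoate | COC(=O)CCCC#CCO | intermediate
16 | methyl (Z)-7-hydroxyhept-5-enoate | COC(=O)CCC/C=C\CO | intermediate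
17 | methyl (Z)-7-iodohept-5-enoate | COC(=O)CCC/C=C\CI | intermediate
18 | lithium cross-conjugated dienolate of 10 (C8=C9–OLi, C12 unchanged; not isolated) | CCCCC[C@@H](/C=C/[C@H]1C=CC(O[Li])=C1)OC(C)=O | intermediate
19 | methyl (5Z)-7-{(1R,2S)-2-[(1E,3S)-3-acetoxyoct-1-en-1-yl]-5-oxocyclopent-3-en-1-yl}hept-5-enoate, (15S)-PGA2 methyl ester 15-acetate | CCCCC[C@@H](/C=C/[C@H]1C=CC(=O)[C@@H]1C/C=C\CCCC(=O)OC)OC(C)=O | target

Total step count: 11.
Longest linear sequence: 7 (steps 1, 2, 3, 4, 5, 6 and 11). The α-chain branch (steps 7–10) joins in step 11.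

## Steps most likely to fail

**Step 5 (the new reaction).**
- Transmetalation of the pinacol ester may be slow.
- Boronate 7 may homocouple oxidatively.
- Insertion anti to the OH would chain-walk to the 3-alkenylcyclopentanone.
- Pd–H may isomerise the skipped diene.
- Pd(II) may shift the allylic acetate 1,3, although the 15-acetate/Δ13 isomer should be the favoured one.
- The ee is unknown. Because 7 is a single enantiomer, any error at C12 appears as a separable diastereomer.

The fallback uses known chemistry, sets out from 7 and comes back at 10. Rhodium(I)-catalysed 1,4-addition of 7 ([Rh(cod)OH]2, dioxane/H2O, 40 °C) to bought (R)-4-(tert-butyldimethylsilyloxy)cyclopent-2-en-1-one F1 takes place anti to the silyloxy group. It gives (1E,3S)-1-[(1S,2R)-2-(tert-butyldimethylsilyloxy)-4-oxocyclopentyl]oct-1-en-3-yl acetate F2. DBU (CH2Cl2, 0 °C) then expels the silanol by E1cB across C10–C11 and gives 10. In this fallback C12 is set by substrate control and step 6 is not needed.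

**Step 11.**
- Proton transfer between 18 and the product may cause dialkylation.
- A 1,5-hydrogen shift or γ-deprotonation in 18 could erode C12 or lead to the PGB-type dienone.
- Iodide 17 may isomerise from Z to E.
- The base may attack the acetate.

The fallback sets out from 5 (isolated here) and 17 and comes back at 19. It builds both side-chain bonds by a three-component coupling on a β-silyloxy enone and makes the ring double bond afterwards.
1. Alcohol 5 is silylated (TBSCl, imidazole) to (S)-3-(tert-butyldimethylsilyloxy)oct-1-yne F3.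
2. Hydrozirconation–iodination (Cp2ZrHCl; I2) gives (S,E)-3-(tert-butyldimethylsilyloxy)-1-iodooct-1-ene F4.
3. Iodine–lithium exchange (t-BuLi, −78 °C) and Me2Zn give lithium (S,E)-[3-(tert-butyldimethylsilyloxy)oct-1-enyl]dimethylzincate F5.
4. F5 adds to (R)-4-(tert-butyldimethylsilyloxy)cyclopent-2-en-1-one F1 anti to its silyloxy group.
5. The resulting lithium dimethylzinc enolate F6 is alkylated in the same flask by 17 (HMPA, −40 °C) anti to the new side chain, giving 11,15-bis-O-(tert-butyldimethylsilyl)-PGE2 methyl ester F7.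
6. HF·pyridine (MeCN) gives PGE2 methyl ester F8.
7. Ac2O, pyridine and DMAP give PGE2 methyl ester 11,15-diacetate F9, which loses the 11-acetate by E1cB under the same mild base to give 19.

**Step 1.** The enolisable acid chloride may form the ketene with Et3N, or decarbonylate on Pd. The fallback sets out from 2 and comes back at 3. Alkyne 2 is lithiated (n-BuLi, THF, −78 °C) and added to bought hexanal F10 to give rac-1-(trimethylsilyl)oct-1-yn-3-ol F11. This is oxidised (MnO2, CH2Cl2) to 3. The stereocentre is still set afterwards in step 2.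

## Further compounds
F1 | step 5 | (R)-4-(tert-butyldimethylsilyloxy)cyclopent-2-en-1-one (bought) | O=C1C[C@@H](O[Si](C)(C)C(C)(C)C)C=C1
F2 | step 5 | (1E,3S)-1-[(1S,2R)-2-(tert-butyldimethylsilyloxy)-4-oxocyclopentyl]oct-1-en-3-yl acetate | CCCCC[C@@H](/C=C/[C@H]1[C@@H](CC(=O)C1)O[Si](C)(C)C(C)(C)C)OC(C)=O
F3 | step 11 | (S)-3-(tert-butyldimethylsilyloxy)oct-1-yne | CCCCC[C@@H](C#C)O[Si](C)(C)C(C)(C)C
F4 | step 11 | (S,E)-3-(tert-butyldimethylsilyloxy)-1-iodooct-1-ene | CCCCC[C@@H](/C=C/I)O[Si](C)(C)C(C)(C)C
F5 | step 11 | lithium (S,E)-[3-(tert-butyldimethylsilyloxy)oct-1-enyl]dimethylzincate | CCCCC[C@@H](/C=C/[Zn-](C)C)O[Si](C)(C)C(C)(C)C.[Li+]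
F6 | step 11 | lithium dimethylzinc enolate (C8=C9–O–Zn) of the conjugate adduct | CCCCC[C@@H](/C=C/[C@H]1[C@@H](CC(O[Zn-](C)C)=C1)O[Si](C)(C)C(C)(C)C)O[Si](C)(C)C(C)(C)C.[Li+]
F7 | step 11 | 11,15-bis-O-(tert-butyldimethylsilyl)-PGE2 methyl ester | CCCCC[C@@H](/C=C/[C@H]1[C@@H](CC(=O)[C@@H]1C/C=C\CCCC(=O)OC)O[Si](C)(C)C(C)(C)C)O[Si](C)(C)C(C)(C)C
F8 | step 11 | PGE2 methyl ester | CCCCC[C@@H](/C=C/[C@H]1[C@@H](CC(=O)[C@@H]1C/C=C\CCCC(=O)OC)O)O
F9 | step 11 | PGE2 methyl ester 11,15-diacetate | CCCCC[C@@H](/C=C/[C@H]1[C@@H](CC(=O)[C@@H]1C/C=C\CCCC(=O)OC)OC(C)=O)OC(C)=O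
F10 | step 1 | hexanal (bought) | CCCCCC=O
F11 | step 1 | rac-1-(trimethylsilyl)oct-1-yn-3-ol | CCCCCC(O)C#C[Si](C)(C)C
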